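**Plan** (drimane numbering: ring A = C1–C5 + C10, ring B = C5–C10, C4 = CMe2, C11 links C9 to ring C = C1'–C6'; C3' carbinol, C4' bears CH2O, C6' ketone)
Cuts: side-chain ester C–O; oxirane, C3'–OH and C6'=O back to a p-methoxyphenol (ring C); C8=CH2 back to C8=O; then C3–C4 of ring A, made while a temporary C4–C7 bond is broken; C10–C1 and C9–C11 by conjugate addition and enolate alkylation.
Enabling feature: C4 hangs on C5 of ring B and C7 is alpha to the C8 carbonyl, so tying C4 to C7 gives the cyclobutane of (1R,5R)-verbenone; a ketyl-type radical at C8 cleaves C7–C4 and frees a C4 radical.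
Forward: ring C (bought as an arene) and ring B (inside verbenone) are joined in a three-component coupling; the strain-release radical cascade closes ring A last; ring C is then oxidised, reduced and acylated.
Stereochemistry: C5 from verbenone; C10 by copper-mediated addition anti to the CMe2 bridge (hence trans fusion); C9 by equilibration; C1'/C2' by catalyst-controlled epoxidation; C3' by directed hydride delivery; side-chain carbinol by esterase desymmetrisation.

Key step: step 8

Remarks and assumptions
- Abbreviations: TIPS = triisopropylsilyl; ArCH2 = [5-methoxy-2-(TIPS-oxy)-4-(TIPS-oxymethyl)phenyl]methyl. Pinane C1/C2/C3/C4/C5/C6/C7 = drimane C7/C8/C9/C10/C5/C4/C6.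
- The oxirane is put in by late oxidation of the existing six-membered ring C; the three carbocycles are complete after step 8.
- Assumption: N-benzylcinchonidinium chloride delivers the hydroperoxide to the face that gives the oxirane of the target; if the sense is opposite, the pseudoenantiomeric cinchoninium salt takes its place.
- Assumption: pig liver esterase hydrolyses diester 23 to the (S)-half ester 24.

**Step 1**
Reactants: 1 4-bromo-2,5-dimethoxybenzaldehyde
Product: 2 4-bromo-2-hydroxy-5-methoxybenzaldehyde
Conditions: BCl3, CH2Cl2, −78 to 0 °C; H2O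
Reagents that add atoms: none
Why: BCl3 binds the aldehyde oxygen and cleaves only the chelated ortho methyl ether (Lewis-acid demethylation), which frees the phenol that later becomes the C6' ketone while the C3' oxygen stays methylated.

**Step 2**
Reactants: 2 4-bromo-2-hydroxy-5-methoxybenzaldehyde
Product: 3 2-hydroxy-4-(hydroxymethyl)-5-methoxybenzaldehyde
Conditions: Bu3SnCH2OH, Pd(PPh3)4 (5 mol %), dioxane, 90 °C
Reagents that add atoms: (tributylstannyl)methanol, CCCC[Sn](CCCC)(CCCC)CO
Why: Stille coupling of the aryl bromide with the hydroxymethylstannane puts in the C4' CH2OH carbon regiospecifically and tolerates the free phenol and the aldehyde.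

**Step 3**
Reactants: 3 2-hydroxy-4-(hydroxymethyl)-5-methoxybenzaldehyde
Product: 4 5-methoxy-2-(TIPS-oxy)-4-(TIPS-oxymethyl)benzaldehyde
Conditions: TIPSOTf (2.4 equiv), 2,6-lutidine, CH2Cl2, 0 °C
Reagents that add atoms: triisopropylsilyl trifluoromethanesulfonate, CC(C)[Si](C(C)C)(C(C)C)OS(=O)(=O)C(F)(F)F
Why: Silyl triflate with a hindered base protects the hydrogen-bonded phenol and the primary alcohol in one operation as fluoride-labile silyl ethers that resist the later bases, radicals and ylide (silylation).

**Step 4**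
Reactants: 4 5-methoxy-2-(TIPS-oxy)-4-(TIPS-oxymethyl)benzaldehyde
Product: 5 [5-methoxy-2-(TIPS-oxy)-4-(TIPS-oxymethyl)phenyl]methanol
Conditions: NaBH4, MeOH/THF, −20 °C; AcOH quench
Reagents that add atoms: none
Why: Borohydride reduction of the aryl aldehyde gives the benzylic alcohol (future C11); low temperature and an acidic quench should avoid O-to-O silyl migration.

**Step 5**
Reactants: 5 [5-methoxy-2-(TIPS-oxy)-4-(TIPS-oxymethyl)phenyl]methanol
Product: 6 benzylic bromide ArCH2Br
Conditions: CBr4, PPh3, CH2Cl2, 0 °C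
Reagents that add atoms: carbon tetrabromide, BrC(Br)(Br)Br
Why: The Appel reaction turns the benzylic alcohol into the bromide under neutral conditions that leave both silyl ethers intact.

**Step 6**
Reactants: 7 (1R,5R)-(+)-verbenone; 8 2-(1,3-dioxan-2-yl)ethylmagnesium bromide; 6 benzylic bromide ArCH2Br
Product: 10 bicyclic keto acetal (pinane C4: methyl syn and dioxanylethyl anti to the CMe2 bridge; pinane C3: ArCH2 anti to the bridge), via bromomagnesium enolate 9 (not isolated)
Conditions: 8 (1.1 equiv), CuBr·SMe2 (10 mol %), THF, −40 °C; then 6 (1.3 equiv), DMPU, −40 to 0 °C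
Reagents that add atoms: none
Why: Copper-catalysed 1,4-addition of the Grignard reagent sets C10 (the chain enters anti to the CMe2 bridge and leaves the methyl syn to it), and the regiodefined enolate, which can only react at C9 because C7 is a bridgehead, is benzylated in the same flask (conjugate addition–enolate alkylation); the C9 configuration is corrected in step 9.

**Step 7**
Reactants: 10 bicyclic keto acetal
Product: 12 bicyclic keto (E)-tosylhydrazone, via keto aldehyde 11 (not isolated)
Conditions: TsNHNH2 (1.2 equiv), 1 M aq HCl (cat.), THF, 40 °C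
Reagents that add atoms: 4-methylbenzenesulfonohydrazide, Cc1ccc(cc1)S(=O)(=O)NN
Why: Acid-catalysed acetal hydrolysis with condensation in the same flask gives the aldehyde tosylhydrazone (hydrazone formation), the hindered bicyclic ketone being untouched.

**Step 8**
Reactants: 12 bicyclic keto (E)-tosylhydrazone
Product: 15 trans-fused ketone with ring A closed (9α-ArCH2-4,4,10β-trimethyl-5α-decalin-8-one), via stannyl enol ether diazene 13 (not isolated), via stannyl enol ether 14 (not isolated)
Conditions: Bu3SnH (1.3 equiv), AIBN (0.2 equiv), benzene, 80 °C, syringe-pump addition of the hydride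
Reagents that add atoms: none
Why: Proposed new method: Bu3Sn• adds to the C8 carbonyl oxygen to give an O-stannyl ketyl whose C7–C4 cyclobutane bond lies beta to the radical centre, so beta-scission (driven by cyclobutane strain and giving a tertiary radical, whereas cleavage of C7–C6 would give a primary one) releases the Me2C4 radical on C5 and the C7=C8 tin enolate of ring B. The nucleophilic tertiary radical adds 6-exo-trig to the electrophilic hydrazone carbon C3 and closes ring A through a chair in which C5–C4 and C10–C1 are both equatorial on ring B; because these two bonds were fixed trans in step 6 the fusion can only be trans, and no new permanent stereocentre arises. The hydrazinyl radical expels the toluenesulfonyl radical, which carries the chain by abstracting hydrogen from Bu3SnH, and the monoalkyl diazene 13 loses N2 to leave C3 as CH2, so the tether helper is traceless and the sulfinic acid protonates tin enolate 14 at C7 to give 15. The closest known reaction types are the O-stannyl ketyl ring opening of strained cycloalkyl ketones and the tin-hydride radical cyclisation onto sulfonylhydrazones with loss of sulfinate and N2; their merger, started from a pinane ketone, is the new element. The step needs beta-scission to outrun both hydrogen transfer to the ketyl and its direct addition to the hydrazone, which slow addition of the hydride and the bridged bicyclo[3.3.1] ring that direct addition would have to build across C9 (whose arylmethyl group sits on the same face) should secure.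

**Step 9**
Reactants: 15 9α-ArCH2 trans-decalin-8-one
Product: 16 9β-ArCH2-4,4,10β-trimethyl-5α-decalin-8-one
Conditions: t-BuOK (0.3 equiv), t-BuOH/THF, 40 °C
Reagents that add atoms: none
Why: Base-mediated epimerisation through the C8 enolate should place the C9 arylmethyl group equatorial (β), away from the three syn-axial hydrogens it meets in the 9α epimer (thermodynamic control).

**Step 10**
Reactants: 16 9β-ArCH2 trans-decalin-8-one
Product: 17 9β-ArCH2-4,4,10β-trimethyl-8-methylene-5α-decalin
Conditions: Ph3PCH3Br, KHMDS, toluene, 0 to 80 °C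
Reagents that add atoms: methyltriphenylphosphonium bromide, C[P+](c1ccccc1)(c1ccccc1)c1ccccc1.[Br-]
Why: Wittig methylenation of the C8 ketone gives the exocyclic C8=C12 alkene; C9 is already in its stable configuration, so the basic ylide cannot erode it.

**Step 11**
Reactants: 17 bis-silyl ether alkene
Product: 18 phenol (17 with both silyl groups removed: free C6' OH and C4' CH2OH)
Conditions: Bu4NF (2.5 equiv), THF, 0 °C to rt
Reagents that add atoms: none
Why: Fluoride cleaves the aryl and the benzylic silyl ether (desilylation) and frees the p-methoxyphenol and the C4' hydroxymethyl group.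

**Step 12**
Reactants: 18 phenol
Product: 19 quinone monoketal (C6' ketone; C3' dimethyl ketal)
Conditions: PhI(OAc)2, MeOH, 0 °C
Reagents that add atoms: methanol, CO
Why: Oxidative dearomatisation of the p-methoxyphenol with the hypervalent iodine reagent in methanol gives the quinone monoketal with the ketone at the former phenol carbon C6' and the ketal at C3'.

**Step 13**
Reactants: 19 quinone monoketal
Product: 20 C1'–C2' epoxy ketal (oxirane face as in the target)
Conditions: t-BuOOH, N-benzylcinchonidinium chloride (10 mol %), aq NaOH, toluene, 0 °C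
Reagents that add atoms: tert-butyl hydroperoxide, CC(C)(C)OO
Why: Nucleophilic (Weitz–Scheffer) epoxidation attacks the enone double bond C1'=C2', whose beta-carbon C2' is unsubstituted, in preference to C4'=C5' with its fully substituted beta-carbon, and the chiral ammonium hydroperoxide ion pair selects the face (phase-transfer catalysis, reagent control of C1' and C2').

**Step 14**
Reactants: 20 epoxy ketal
Product: 21 epoxyquinone (C3' and C6' ketones)
Conditions: PPTS, acetone/H2O, 40 °C
Reagents that add atoms: water, O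
Why: Mild acid hydrolysis of the dimethyl ketal unveils the C3' ketone; the oxirane, deactivated by its two flanking carbonyl carbons, and the exocyclic alkene should survive.

**Step 15**
Reactants: 21 epoxyquinone
Product: 22 epoxyquinol diol (C3' OH trans to the oxirane oxygen; free C4' CH2OH)
Conditions: NaBH(OAc)3, AcOH, MeCN, −20 °C
Reagents that add atoms: none
Why: The C4' hydroxymethyl group binds the triacetoxyborohydride and delivers hydride only to the neighbouring C3' carbonyl (hydroxyl-directed reduction); hydride should enter on the oxirane face because the other face is screened by the C1' decalinylmethyl group, which lies 1,3-syn-axial to that trajectory, giving the alcohol trans to the oxirane oxygen.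

**Step 16**
Reactants: 23 dimethyl 3-hydroxy-3-methylpentanedioate
Product: 24 (S)-3-hydroxy-5-methoxy-3-methyl-5-oxopentanoic acid
Conditions: pig liver esterase, pH 8 phosphate buffer, rt; extraction at pH 2
Reagents that add atoms: water, O
Why: Esterase-catalysed hydrolysis of one enantiotopic ester group of the prochiral diester sets the quaternary carbinol centre of the side chain (enzymatic desymmetrisation).

**Step 17**
Reactants: 22 epoxyquinol diol; 24 (S)-half ester
Product: 25 methyl ester of the target (primary C4' CH2O acylated)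
Conditions: EDC·HCl, DMAP (cat.), CH2Cl2, −20 °C
Reagents that add atoms: none
Why: Carbodiimide (Steglich) esterification acylates the unhindered primary allylic alcohol faster than the secondary C3' alcohol flanked by the oxirane; the tertiary alcohol of the acid does not react.

**Step 18**
Reactants: 25 methyl ester of the target
Product: 26 target CNP0158101.2
Conditions: pig liver esterase, pH 7.2 phosphate buffer/acetone, rt; extraction at pH 4
Reagents that add atoms: water, O
Why: The esterase should hydrolyse the small methyl ester at neutral pH and leave the hindered ester of the bulky allylic alcohol, the oxirane and the enone untouched (enzymatic ester hydrolysis).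

**Compound list**
1 | 4-bromo-2,5-dimethoxybenzaldehyde | COc1cc(C=O)c(OC)cc1Br | starting material
2 | 4-bromo-2-hydroxy-5-methoxybenzaldehyde | COc1cc(C=O)c(O)cc1Br | intermediate
3 | 2-hydroxy-4-(hydroxymethyl)-5-methoxybenzaldehyde | COc1cc(C=O)c(O)cc1CO | intermediate
4 | 5-methoxy-2-(TIPS-oxy)-4-(TIPS-oxymethyl)benzaldehyde | COc1cc(C=O)c(O[Si](C(C)C)(C(C)C)C(C)C)cc1CO[Si](C(C)C)(C(C)C)C(C)C | intermediate
5 | [5-methoxy-2-(TIPS-oxy)-4-(TIPS-oxymethyl)phenyl]methanol | COc1cc(CO)c(O[Si](C(C)C)(C(C)C)C(C)C)cc1CO[Si](C(C)C)(C(C)C)C(C)C | intermediate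
6 | 1-(bromomethyl)-5-methoxy-2-(TIPS-oxy)-4-(TIPS-oxymethyl)benzene (ArCH2Br) | COc1cc(CBr)c(O[Si](C(C)C)(C(C)C)C(C)C)cc1CO[Si](C(C)C)(C(C)C)C(C)C | intermediate
7 | (1R,5R)-(+)-verbenone, (1R,5R)-4,6,6-trimethylbicyclo[3.1.1]hept-3-en-2-one | CC1=CC(=O)[C@@H]2C[C@H]1C2(C)C | starting material
8 | 2-(1,3-dioxan-2-yl)ethylmagnesium bromide | Br[Mg]CCC1OCCCO1 | starting material
9 | bromomagnesium enolate of 4-[2-(1,3-dioxan-2-yl)ethyl]-4,6,6-trimethylbicyclo[3.1.1]heptan-2-one, chain anti to the CMe2 bridge | C[C@@]1(CCC2OCCCO2)C=C(O[Mg]Br)[C@@H]2C[C@H]1C2(C)C | intermediate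
10 | 3-(ArCH2)-4-[2-(1,3-dioxan-2-yl)ethyl]-4,6,6-trimethylbicyclo[3.1.1]heptan-2-one; 4-methyl syn, chain and ArCH2 anti to the CMe2 bridge | C[C@@]1(CCC2OCCCO2)[C@H](Cc2cc(OC)c(CO[Si](C(C)C)(C(C)C)C(C)C)cc2O[Si](C(C)C)(C(C)C)C(C)C)C(=O)[C@@H]2C[C@H]1C2(C)C | intermediate
11 | keto aldehyde: 10 with a 3-oxopropyl chain in place of the dioxanylethyl chain | C[C@@]1(CCC=O)[C@H](Cc2cc(OC)c(CO[Si](C(C)C)(C(C)C)C(C)C)cc2O[Si](C(C)C)(C(C)C)C(C)C)C(=O)[C@@H]2C[C@H]1C2(C)C | intermediate
12 | (E)-tosylhydrazone of aldehyde 11 | C[C@@]1(CC/C=N/NS(=O)(=O)c2ccc(C)cc2)[C@H](Cc2cc(OC)c(CO[Si](C(C)C)(C(C)C)C(C)C)cc2O[Si](C(C)C)(C(C)C)C(C)C)C(=O)[C@@H]2C[C@H]1C2(C)C | intermediate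
13 | tributylstannyl enol ether (C7=C8) of the ring A-closed decalone carrying a diazenyl group on C3 (C3 configuration open) | CCCC[Sn](CCCC)(CCCC)OC1=CC[C@H]2C(C)(C)C(N=N)CC[C@]2(C)[C@@H]1Cc1cc(OC)c(CO[Si](C(C)C)(C(C)C)C(C)C)cc1O[Si](C(C)C)(C(C)C)C(C)C | intermediate
14 | tributylstannyl enol ether (C7=C8) of ketone 15 | CCCC[Sn](CCCC)(CCCC)OC1=CC[C@H]2C(C)(C)CCC[C@]2(C)[C@@H]1Cc1cc(OC)c(CO[Si](C(C)C)(C(C)C)C(C)C)cc1O[Si](C(C)C)(C(C)C)C(C)C | intermediate
15 | 9α-(ArCH2)-4,4,10β-trimethyl-5α-decalin-8-one (trans-fused, 9-epi) | O=C1CC[C@H]2C(C)(C)CCC[C@]2(C)[C@@H]1Cc1cc(OC)c(CO[Si](C(C)C)(C(C)C)C(C)C)cc1O[Si](C(C)C)(C(C)C)C(C)C | intermediate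
16 | 9β-(ArCH2)-4,4,10β-trimethyl-5α-decalin-8-one | O=C1CC[C@H]2C(C)(C)CCC[C@]2(C)[C@H]1Cc1cc(OC)c(CO[Si](C(C)C)(C(C)C)C(C)C)cc1O[Si](C(C)C)(C(C)C)C(C)C | intermediate
17 | 9β-(ArCH2)-4,4,10β-trimethyl-8-methylene-5α-decalin | C=C1CC[C@H]2C(C)(C)CCC[C@]2(C)[C@H]1Cc1cc(OC)c(CO[Si](C(C)C)(C(C)C)C(C)C)cc1O[Si](C(C)C)(C(C)C)C(C)C | intermediate
18 | 4-(hydroxymethyl)-5-methoxy-2-[(8-methylene-4,4,10β-trimethyl-5α-decalin-9β-yl)methyl]phenol | C=C1CC[C@H]2C(C)(C)CCC[C@]2(C)[C@H]1Cc1cc(OC)c(CO)cc1O | intermediate
19 | 5-(hydroxymethyl)-4,4-dimethoxy-2-[(decalinyl)methyl]cyclohexa-2,5-dien-1-one (quinone monoketal) | C=C1CC[C@H]2C(C)(C)CCC[C@]2(C)[C@H]1CC1=CC(OC)(OC)C(CO)=CC1=O | intermediate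
20 | C1'–C2' epoxide of 19 (oxirane face as in the target) | C=C1CC[C@H]2C(C)(C)CCC[C@]2(C)[C@H]1C[C@]12O[C@H]1C(OC)(OC)C(CO)=CC2=O | intermediate
21 | epoxyquinone: C1'–C2' oxirane, C3' and C6' ketones, C4' CH2OH | C=C1CC[C@H]2C(C)(C)CCC[C@]2(C)[C@H]1C[C@]12O[C@H]1C(=O)C(CO)=CC2=O | intermediate
22 | epoxyquinol diol: 5,6-epoxy-4-hydroxy-3-(hydroxymethyl)-6-[(decalinyl)methyl]cyclohex-2-en-1-one, OH trans to the oxirane oxygen | C=C1CC[C@H]2C(C)(C)CCC[C@]2(C)[C@H]1C[C@]12O[C@H]1[C@H](O)C(CO)=CC2=O | intermediate
23 | dimethyl 3-hydroxy-3-methylpentanedioate | COC(=O)CC(C)(O)CC(=O)OC | starting material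
24 | (S)-3-hydroxy-5-methoxy-3-methyl-5-oxopentanoic acid | OC(=O)C[C@](C)(O)CC(=O)OC | intermediate
25 | methyl ester of the target (side-chain CO2Me) | C=C1CC[C@H]2C(C)(C)CCC[C@]2(C)[C@H]1C[C@]12O[C@H]1[C@H](O)C(COC(=O)C[C@](C)(O)CC(=O)OC)=CC2=O | intermediate
26 | CNP0158101.2 | C=C1CC[C@H]2C(C)(C)CCC[C@]2(C)[C@H]1C[C@]12O[C@H]1[C@H](O)C(COC(=O)C[C@](C)(O)CC(=O)O)=CC2=O | target

**Total step count:** 18
**Longest linear sequence:** 17 steps (steps 1–15, 17, 18)

**Steps most likely to fail**

Step 8 (proposed new method). The stannyloxy radical may add directly to the hydrazone carbon before the cyclobutane opens, or the ketyl or the tertiary radical may take up hydrogen before fragmentation or cyclisation, so that ring A is not closed. The fallback closes ring A by polar strain release and metathesis. It sets out from 7 and 6: vinylmagnesium bromide with CuBr·SMe2 adds to 7 and the enolate is benzylated with 6 as in step 6, giving the vinyl bicyclic ketone F1. TiCl4 with allyltrimethylsilane in CH2Cl2 at −78 °C opens the cyclobutane by heterolysis of C7–C4, and the tertiary cation is captured by the allylsilane (Hosomi–Sakurai type) to give the diene ketone F2. Ring-closing metathesis with the second-generation Grubbs catalyst joins C1 and C2 to give the octalone F3, and hydrogenation (H2, Pd/C) returns to the route at 15.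

Step 13. Facial selectivity may be poor if the ion pair does not discriminate the two faces of the flat dienone, or if the remote decalin opposes the catalyst. The fallback replaces catalyst control by an auxiliary. It sets out from 19: acetal exchange with (2S,4S)-pentane-2,4-diol (PPTS) gives the spiro-dioxane monoketal F4, whose axial methyl group screens one face of the C1'=C2' bond. Epoxidation with t-BuOOH and DBU gives the epoxide F5 (the enantiomeric diol is taken if the screened face is the wrong one), and hydrolysis as in step 14 returns to the route at 21.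

Step 15. Hydride may enter anti to the oxirane oxygen and give the C3' epimer. The fallback accepts this outcome and inverts the centre. It sets out from 21: reduction with NaBH4 and CeCl3·7H2O (Luche) gives the cis epoxy diol F6, and acylation of the primary alcohol with 24 as in step 17 gives the ester F7. Mitsunobu inversion at C3' with formic acid (PPh3, DIAD) gives the trans formate F8, and methanolysis of the formate (KHCO3, MeOH) returns to the route at 25.

**Further compounds**
F1 | step 8 | 3-(ArCH2)-4,6,6-trimethyl-4-vinylbicyclo[3.1.1]heptan-2-one (vinyl and ArCH2 anti to the CMe2 bridge) | C[C@@]1(C=C)[C@H](Cc2cc(OC)c(CO[Si](C(C)C)(C(C)C)C(C)C)cc2O[Si](C(C)C)(C(C)C)C(C)C)C(=O)[C@@H]2C[C@H]1C2(C)C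
F2 | step 8 | 2-(ArCH2)-3-methyl-4-(2-methylpent-4-en-2-yl)-3-vinylcyclohexanone (ring B ketone; vinyl on C10 and CMe2-allyl on C5 trans) | O=C1CC[C@@H](C(C)(C)CC=C)[C@](C)(C=C)[C@@H]1Cc1cc(OC)c(CO[Si](C(C)C)(C(C)C)C(C)C)cc1O[Si](C(C)C)(C(C)C)C(C)C
F3 | step 8 | 9α-(ArCH2)-4,4,10β-trimethyl-5α-octal-1-en-8-one (trans-fused, C1=C2) | O=C1CC[C@H]2C(C)(C)CC=C[C@]2(C)[C@@H]1Cc1cc(OC)c(CO[Si](C(C)C)(C(C)C)C(C)C)cc1O[Si](C(C)C)(C(C)C)C(C)C
F4 | step 13 | quinone monoketal of 19 with a (4S,6S)-4,6-dimethyl-1,3-dioxane spiro ketal at C3' | C=C1CC[C@H]2C(C)(C)CCC[C@]2(C)[C@H]1CC1=CC2(O[C@@H](C)C[C@H](C)O2)C(CO)=CC1=O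
F5 | step 13 | C1'–C2' epoxide of F4 (oxirane face as in the target) | C=C1CC[C@H]2C(C)(C)CCC[C@]2(C)[C@H]1C[C@]12O[C@H]1C1(O[C@@H](C)C[C@H](C)O1)C(CO)=CC2=O
F6 | step 15 | C3' epimer of diol 22 (OH cis to the oxirane oxygen) | C=C1CC[C@H]2C(C)(C)CCC[C@]2(C)[C@H]1C[C@]12O[C@H]1[C@@H](O)C(CO)=CC2=O
F7 | step 15 | C3' epimer of ester 25 | C=C1CC[C@H]2C(C)(C)CCC[C@]2(C)[C@H]1C[C@]12O[C@H]1[C@@H](O)C(COC(=O)C[C@](C)(O)CC(=O)OC)=CC2=O
F8 | step 15 | C3' formate of ester 25 (formyloxy trans to the oxirane oxygen) | C=C1CC[C@H]2C(C)(C)CCC[C@]2(C)[C@H]1C[C@]12O[C@H]1[C@H](OC=O)C(COC(=O)C[C@](C)(O)CC(=O)OC)=CC2=O
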